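**Assumption on the chemistry:** the trans-epoxy ketone 6 must be the (2R,3S) isomer, because retention at its carbonyl-bearing oxirane carbon and inversion at its benzylic carbon lead to the (2R,3R) chromanone; the glycidate that supplies it therefore needs an epoxidation catalyst of the L-fructose series, not the common D-series one.

## Structural features

The target is a 2,3-dihydroflavonol: ring A (a benzo ring with a hydroxyl at C5 and a methoxyl at C7) is fused through C4a and C8a to the dihydropyranone ring C, and ring B, a free catechol, hangs from C2 by one C–C bond. C2 and C3 are neighbouring stereocentres, both R, with the aryl group and the acetoxy group trans and diequatorial; C3 lies alpha to the C4 ketone and carries the only ester. The alpha-acetoxy ketone is base-labile and its C3–H is enolisable. The free catechol is easily oxidised, and its para hydroxyl can open ring C through a quinone methide and so epimerise C2. Ring C can also be dehydrogenated to the flavonol. The C5 hydroxyl is tied to the C4 carbonyl by a six-membered hydrogen bond, which makes it the least nucleophilic oxygen of the molecule. The real difficulty is the differentiation of the oxygens (O1 in the ring, C5 hydroxyl free, C7 oxygen methylated, C3 oxygen acetylated, both ring B phenols free) together with absolute control of the trans pair C2/C3. The key step uses the 1,3,5-alternation of O1, the C5 oxygen and the C7 oxygen around ring A, with the acyl carbon C4 on C4a: this is the pattern of a folded 3,5,7-triketo ester, which a 4-methoxy-2-pyranone stores with the C7 oxygen already methylated. It also uses the C2–O1 bond, which is benzylic to the para-oxygenated ring B and can therefore be made by a ring A phenoxide opening a trans-epoxide.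

## Logic of the disconnections

11 to 10. The two phenolic O–H bonds of ring B are traced back to O–benzyl bonds. The catechol is kept masked to the end so that no free para hydroxyl is present under basic conditions and no oxidation-prone diol is carried through the route. The price is that the last step must be neutral and must spare the acetate, the aryl ketone and the benzylic C2–O1 bond, which points to hydrogenolysis.

10 to 9. The acyl C–O bond at the C3 oxygen is cut. An acetate could not pass through the basic ring-forming step, and the C3 oxygen is born there as an alkoxide. The gain is an intermediate with only two free hydroxyls of very different character. The forward step must acylate the secondary alcohol and leave the hydrogen-bonded C5 phenol alone.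

9 to 6 (through 8 and 7). The O1–C2 bond and the C4a–C5 bond are cut. Opening ring C at the benzylic carbon gives 8, an epoxy ketone on a symmetrical 2,6-dihydroxy-4-methoxyphenyl ring. Opening ring A by a retro-Claisen cut gives 7, and lactonisation of its enol gives 6. Two rings and all protecting-group questions of ring A disappear at once. The forward step has to fold the chain in the Claisen and not the aldol sense, and has to open the oxirane at the benzylic carbon with inversion. The benzyl ethers are kept in 6 because an ester or silyl group on the para oxygen would be cleaved by methoxide to a phenoxide that expels the epoxide oxygen as a quinone methide.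

6 to 3 and 4 (through 5). The bond between the ketone carbon and its methylene neighbour is cut. This separates a carbanion at the pyranone methyl group from an acyl donor that already carries both stereocentres, so the route becomes convergent. The forward step must acylate at the ester without touching the oxirane, and must cope with a product that is more acidic than the carbanion precursor.

3 to 2. Both C–O bonds of the oxirane are cut, leaving an E-alkene. All the absolute stereochemistry of the route is concentrated in one catalytic oxygen transfer. The demand is face selectivity in the sense that gives the (2R,3S) epoxide, and conditions mild enough for an acid-sensitive aryl oxirane.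

2 to 1. The C=C bond is cut to the aldehyde and a two-carbon phosphonate reagent. The only demand is E selectivity, which a stabilised phosphonate anion secures.

## Other disconnections considered

**Alternative 1:** The cut goes through O1–C2 and C3–C4 of ring C. In the forward direction a chiral phosphoric acid would dehydrate 2-(hydroxymethyl)-3,5-dimethoxyphenol A1 to its ortho-quinone methide. This heterodiene would add to (E)-2-[3,4-bis(benzyloxy)phenyl]ethenyl acetate A2 in an inverse-demand [4+2] cycloaddition to give (2R,3S)-2-[3,4-bis(benzyloxy)phenyl]-5,7-dimethoxychroman-3-yl acetate A3. The descriptor at C3 of A3 differs from that of the target only because C4 is a methylene; the spatial arrangement is the same trans one.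

- In favour: the step is convergent and catalytic. It sets both stereocentres at once, with the trans relation copied from the E geometry of A2, which is one stereocentre more than the chosen key step creates; on this count the alternative is better. The acetate is in place from the start, so no hydroxyl has to be singled out later; here too it is better.
- Against: A3 is at the flavan oxidation level. C4 would have to be oxidised to the ketone next to the doubly activated C2–H. Ring A arrives as a dimethyl ether, so the C5 oxygen must be demethylated selectively. That is possible only once the C4 carbonyl exists, and needs boron or aluminium halides that also attack benzyl ethers and the acetate. The quinone methide from A1 has no stabilising substituent on its methylene carbon, unlike the substrates on which phosphoric acid control is established. A2 is a weak two-electron partner whose regiochemistry rests on the aryl group outweighing the acetoxy group, and it is hard to obtain as a single E isomer.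
- Comparison: on structure the alternative builds one ring, the chosen plan two. On mechanism it is an ion-pair-controlled cycloaddition against a substrate-controlled ionic cascade; neither is clearly more reliable. On step economy the two are about equal up to the key step, but the alternative then needs oxidation, demethylation and deprotection where the chosen plan needs acetylation and deprotection.

**Alternative 2:** The cut goes through C4a–C5 and C8–C8a, so that ring A is made last. In the forward direction (1E)-1,3-dimethoxy-1-(trimethylsilyloxy)buta-1,3-diene A5 would add across the brominated double bond of (2R,3R)-2-[3,4-bis(benzyloxy)phenyl]-5-bromo-4-oxo-3,4-dihydro-2H-pyran-3-yl acetate A4. Loss of HBr and methanol would then aromatise the new ring to (2R,3R)-2-[3,4-bis(benzyloxy)phenyl]-5-hydroxy-7-methoxy-4-oxochroman-3-yl acetate A6, which is identical with 10.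

- In favour: the polarity of both partners fixes the regiochemistry, since the nucleophilic diene terminus goes to the oxygen-bearing carbon C8a. Ring A emerges with the C5 hydroxyl free and the C7 oxygen methylated, which is the equal of the chosen plan. The acetate is carried through, so no selective acetylation is needed, and only hydrogenolysis remains after the key step; on both points the alternative is better.
- Against: both stereocentres must already be present in A4. A 2,3-trans 2-aryl-3-acyloxy dihydropyranone is not easily reached in enantiopure form: a hetero-Diels–Alder reaction of 1 with an oxygenated siloxy diene tends to favour the cis isomer, and a bromination follows. The double bond of A4 is a donor-substituted vinylogous ester and a poor dienophile. The base needed to remove HBr meets an epimerisable C3–H alpha to the ketone.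
- Comparison: on structure the alternative forms one ring and no stereocentre in its key step. On mechanism it is a thermal cycloaddition–elimination against an ionic cascade. On step economy it shifts the work to the front: A4 needs an estimated four to five steps against three for 6, so the total is equal or slightly longer, and the stereochemical problem is moved to a less well-solved place.

**Alternative 3:** The cut goes through C8a–O1 and C4–C4a, and then through O1–C2. In the forward direction CsF would release 3,5-dimethoxybenzyne from 3,5-dimethoxy-2-(trimethylsilyl)phenyl trifluoromethanesulfonate A7. The carboxylate of (2R,3S)-3-[3,4-bis(benzyloxy)phenyl]oxirane-2-carboxylic acid A8 (the saponification product of 3) would add to the aryne carbon remote from the neighbouring methoxyl, and the aryl anion would take over the acyl group. The resulting phenoxide would open the oxirane at the benzylic carbon to give (2R,3R)-2-[3,4-bis(benzyloxy)phenyl]-3-hydroxy-5,7-dimethoxychroman-4-one A9.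

- In favour: ring A is bought as an aromatic ring, and the regiochemistry of the aryne addition is dependable. The stereochemical relay from the epoxide is the same as in the chosen plan, so the two are equal there. The fluoride conditions are milder than warm methoxide, which is better for the oxirane.
- Against: ring A arrives as a dimethyl ether, so a selective demethylation at the C5 oxygen is added, with the same conflict with the benzyl ethers as in Alternative 1. The insertion must compete with simple O-arylation to the aryl ester and with attack of the aryl anion on the oxirane. The free acid A8 decarboxylates easily and would have to be used as its caesium salt. A7 needs about three steps of its own.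
- Comparison: on structure the alternative forms one ring and three bonds; the chosen plan forms two rings and two bonds. On mechanism both end with the same phenoxide opening. On step economy the alternative is longer by the demethylation and by the synthesis of A7, and it gives up the main advantage of the chosen plan, a ring A that is born with the correct oxygen pattern.

Key step: step 4

## Route

Step 1
Reactants: 1 3,4-bis(benzyloxy)benzaldehyde
Product: 2 methyl (2E)-3-[3,4-bis(benzyloxy)phenyl]prop-2-enoate
Conditions: (MeO)2P(O)CH2CO2Me, NaH, THF, 0 °C to rt
Reagents that add atoms: trimethyl phosphonoacetate, COC(=O)CP(=O)(OC)OC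
Why: Horner–Wadsworth–Emmons olefination of an aromatic aldehyde with a stabilised phosphonate anion should give the E-cinnamate, because the anti oxaphosphetane forms reversibly and eliminates fastest; the benzyl ethers are inert.

Step 2
Reactants: 2 methyl (2E)-3-[3,4-bis(benzyloxy)phenyl]prop-2-enoate
Product: 3 methyl (2R,3S)-3-[3,4-bis(benzyloxy)phenyl]oxirane-2-carboxylate
Conditions: 4,5-di-O-acetyl-1,2-O-isopropylidene-β-L-erythro-2,3-hexodiulo-2,6-pyranose (0.3 equiv), Oxone (2KHSO5·KHSO4·K2SO4), NaHCO3, Bu4NHSO4, MeCN/aq. Na2EDTA, 0 °C
Reagents that add atoms: potassium peroxymonosulfate (KHSO5, the oxidant in Oxone), [K+].[O-]S(=O)(=O)OO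
Why: Shi epoxidation with the diacetate ketone, the variant that tolerates E-cinnamic esters and resists Baeyer–Villiger destruction; the electron-rich aryl group makes the alkene a good partner for the electrophilic dioxirane. In the spiro transition state, ketones of the D-fructose series give the (2S,3R) glycidate from E-cinnamates, so the L-series ketone is specified to set both stereocentres as (2R,3S), with the trans relation copied from the alkene. The bicarbonate buffer protects the acid-sensitive aryl oxirane.

Step 3
Reactants: 3 methyl (2R,3S)-3-[3,4-bis(benzyloxy)phenyl]oxirane-2-carboxylate; 4 4-methoxy-6-methyl-2H-pyran-2-one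
Product: 6 6-{2-[(2R,3S)-3-[3,4-bis(benzyloxy)phenyl]oxiran-2-yl]-2-oxoethyl}-4-methoxy-2H-pyran-2-one, via (4-methoxy-2-oxo-2H-pyran-6-yl)methyllithium 5 (not isolated)
Conditions: 4 (2.2 equiv), LiN(SiMe3)2 (2.2 equiv), THF, −78 °C; then 3, −78 to −40 °C; aq. NH4Cl
Reagents that add atoms: none
Why: Claisen-type C-acylation of the vinylogous ester enolate 5 by the glycidic ester; the second equivalent of 5 deprotonates the acidic product, which stops further addition. At −78 °C addition to the ester carbonyl should outrun opening of the oxirane, and the oxirane C–H is not enolisable, so both stereocentres are carried over unchanged.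

Step 4
Reactants: 6 6-{2-[(2R,3S)-3-[3,4-bis(benzyloxy)phenyl]oxiran-2-yl]-2-oxoethyl}-4-methoxy-2H-pyran-2-one
Product: 9 (2R,3R)-2-[3,4-bis(benzyloxy)phenyl]-3,5-dihydroxy-7-methoxychroman-4-one, via ring-opened keto ester 7 (not isolated), via aryl epoxy ketone 8 (not isolated)
Conditions: Mg(OMe)2 (4 equiv), degassed MeOH (0.02 M), under argon, rt to 55 °C; then cold 1 M HCl
Reagents that add atoms: none
Why: Methoxide adds to the lactone carbonyl of 6 and opens the ring to the enol-ether keto ester 7, which the divalent magnesium ion holds as a six-membered chelate of its 5,7-diketone enolate. The chelated central carbon then attacks the ester carbonyl in a 6-(enolexo)-exo-trig Claisen condensation that forms the C4a–C5 bond, and loss of methoxide with enolisation aromatises ring A to the 2,6-dihydroxy-4-methoxyphenyl ketone 8. Either of its two equivalent phenoxides then attacks the benzylic oxirane carbon from the side opposite to the breaking C–O bond, a 6-endo-tet opening that forms O1–C2 and closes ring C. The closest known reactions are the Mg(OMe)2 recyclisation of 6-(acylmethyl)-4-methoxy-2-pyranones to 2-acyl-5-methoxyresorcinols and the base-induced cyclisation of 2'-hydroxychalcone epoxides to trans-dihydroflavonols, here run one after the other in the same flask. The new stereocentre C2 is set by inversion at the (S)-configured benzylic carbon, which gives (R), while C3 keeps its (R) configuration because none of its bonds is broken, so the trans-epoxide maps onto the 2,3-trans diequatorial product. Claisen and not aldol folding is secured by the chelate, which deactivates both ketone carbonyls as acceptors and leaves the ester as the only electrophile within six-membered reach of the nucleophilic carbon. Attack at C2 and not at C3 is secured by the 4-benzyloxy group of ring B, which stabilises positive charge at the benzylic carbon in a loose SN2 transition state, whereas 5-exo attack would have to occur at a carbon deactivated by the adjacent carbonyl. Exclusion of air guards 9 against dehydrogenation to the flavonol, and the magnesium alkoxide at C3 disfavours enolisation of the product.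

Step 5
Reactants: 9 (2R,3R)-2-[3,4-bis(benzyloxy)phenyl]-3,5-dihydroxy-7-methoxychroman-4-one
Product: 10 (2R,3R)-2-[3,4-bis(benzyloxy)phenyl]-5-hydroxy-7-methoxy-4-oxochroman-3-yl acetate
Conditions: Ac2O (1.2 equiv), pyridine, CH2Cl2, 0 °C to rt
Reagents that add atoms: acetic anhydride, CC(=O)OC(C)=O
Why: O-acylation of the secondary alcohol; the C5 phenol is locked in a hydrogen bond to the C4 carbonyl and is far less nucleophilic, so with a small excess of anhydride and no acyl-transfer catalyst the reaction should stop at the C3 ester. Pyridine is too weak a base to enolise C3, so the configuration is retained.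

Step 6
Reactants: 10 (2R,3R)-2-[3,4-bis(benzyloxy)phenyl]-5-hydroxy-7-methoxy-4-oxochroman-3-yl acetate
Product: 11 (2R,3R)-2-(3,4-dihydroxyphenyl)-5-hydroxy-7-methoxy-4-oxochroman-3-yl acetate (3-O-acetylpadmatin)
Conditions: H2 (1 atm), 10% Pd/C, EtOAc/THF, rt
Reagents that add atoms: none
Why: Hydrogenolysis of the two aryl benzyl ethers over palladium on carbon under neutral conditions; at ambient pressure and with the reaction stopped at full conversion, the acetate, the chelated aryl ketone and the ring-bound benzylic C2–O1 bond should survive, and no stereocentre is touched.

## Compound list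

1 | 3,4-bis(benzyloxy)benzaldehyde | O=Cc1ccc(OCc2ccccc2)c(OCc2ccccc2)c1 | starting material
2 | methyl (2E)-3-[3,4-bis(benzyloxy)phenyl]prop-2-enoate | COC(=O)/C=C/c1ccc(OCc2ccccc2)c(OCc2ccccc2)c1 | intermediate
3 | methyl (2R,3S)-3-[3,4-bis(benzyloxy)phenyl]oxirane-2-carboxylate | COC(=O)[C@@H]1O[C@H]1c1ccc(OCc2ccccc2)c(OCc2ccccc2)c1 | intermediate
4 | 4-methoxy-6-methyl-2H-pyran-2-one | COC1=CC(=O)OC(C)=C1 | starting material
5 | (4-methoxy-2-oxo-2H-pyran-6-yl)methyllithium | [Li]CC1=CC(OC)=CC(=O)O1 | intermediate (not isolated)
6 | 6-{2-[(2R,3S)-3-[3,4-bis(benzyloxy)phenyl]oxiran-2-yl]-2-oxoethyl}-4-methoxy-2H-pyran-2-one | COC1=CC(=O)OC(CC(=O)[C@@H]2O[C@H]2c2ccc(OCc3ccccc3)c(OCc3ccccc3)c2)=C1 | intermediate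
7 | methyl (2E)-7-[(2R,3S)-3-[3,4-bis(benzyloxy)phenyl]oxiran-2-yl]-3-methoxy-5,7-dioxohept-2-enoate (present as its magnesium chelate) | COC(=O)/C=C(/OC)CC(=O)CC(=O)[C@@H]1O[C@H]1c1ccc(OCc2ccccc2)c(OCc2ccccc2)c1 | intermediate (not isolated)
8 | [(2R,3S)-3-[3,4-bis(benzyloxy)phenyl]oxiran-2-yl](2,6-dihydroxy-4-methoxyphenyl)methanone | COc1cc(O)c(C(=O)[C@@H]2O[C@H]2c2ccc(OCc3ccccc3)c(OCc3ccccc3)c2)c(O)c1 | intermediate (not isolated)
9 | (2R,3R)-2-[3,4-bis(benzyloxy)phenyl]-3,5-dihydroxy-7-methoxychroman-4-one | COc1cc(O)c2c(c1)O[C@H](c1ccc(OCc3ccccc3)c(OCc3ccccc3)c1)[C@@H](O)C2=O | intermediate
10 | (2R,3R)-2-[3,4-bis(benzyloxy)phenyl]-5-hydroxy-7-methoxy-4-oxochroman-3-yl acetate | COc1cc(O)c2c(c1)O[C@H](c1ccc(OCc3ccccc3)c(OCc3ccccc3)c1)[C@@H](OC(C)=O)C2=O | intermediate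
11 | (2R,3R)-2-(3,4-dihydroxyphenyl)-5-hydroxy-7-methoxy-4-oxochroman-3-yl acetate (3-O-acetylpadmatin) | COc1cc(O)c2c(c1)O[C@H](c1ccc(O)c(O)c1)[C@@H](OC(C)=O)C2=O | target

## Step count and least certain steps

Total step count: 6. Longest linear sequence: 6 steps (1 to 11); 4 enters at step 3.

**Step 4 (key step).** Several processes can divert the cascade:
- aldol-type folding of the opened chain to a resorcylate if chelation is incomplete;
- methanolysis of the magnesium-activated oxirane at the benzylic carbon before ring A exists;
- five-membered closure at the carbonyl-bearing oxirane carbon;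
- dehydrogenation of the product by traces of air.

Partial solvolysis need not be fatal: 8 and its benzylic methanol adduct ionise to the same benzylic cation with C3 intact, so a short acid treatment of the crude product should still funnel them to 9.

The fallback gives up the pyranone and uses a preformed ring A. It sets out from 1 and the commercial 1-(2,6-dihydroxy-4-methoxyphenyl)ethanone F1. Both phenols are protected (MOMCl, NaH, DMF) to give 1-[4-methoxy-2,6-bis(methoxymethoxy)phenyl]ethanone F2. Claisen–Schmidt condensation with 1 (KOH, EtOH) gives (E)-3-[3,4-bis(benzyloxy)phenyl]-1-[4-methoxy-2,6-bis(methoxymethoxy)phenyl]prop-2-en-1-one F3. Juliá–Colonna epoxidation (poly-L-leucine, urea–H2O2, DBU, THF) should give [(2R,3S)-3-[3,4-bis(benzyloxy)phenyl]oxiran-2-yl][4-methoxy-2,6-bis(methoxymethoxy)phenyl]methanone F4, though the doubly ortho-substituted enone is expected to react slowly. HCl in MeOH at 45 °C then removes both acetals and closes ring C through the benzylic cation to the trans product. The fallback passes through 8 and comes back to the route at 9.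

**Step 2.** The risks are insufficient face selectivity, slow oxygen transfer with loss of the ketone catalyst, hydrolytic opening of the electron-rich oxirane in the aqueous medium, and the need to prepare the L-series ketone. The fallback replaces catalytic oxygen transfer by a resolution. It sets out from 1. Darzens condensation with methyl chloroacetate (NaOMe, MeOH, −10 °C to rt) gives methyl rac-(2R,3S)-3-[3,4-bis(benzyloxy)phenyl]oxirane-2-carboxylate F5 as the racemic trans ester. Lipase-catalysed enantioselective hydrolysis in toluene/phosphate buffer (Serratia marcescens or Candida rugosa lipase), a resolution type established for trans-3-arylglycidic esters, should consume the (2S,3R) ester. The unhydrolysed ester is 3, where the fallback comes back to the route, at the cost of half the material.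

**Step 3.** The risks are proton transfer from the acidic product to 5, which stalls conversion, attack of 5 on the oxirane, and condensation of 5 with 4. The fallback changes the acyl donor to one that forms a stable tetrahedral chelate. It sets out from 3. Saponification (KOH, EtOH, 0 °C) gives potassium (2R,3S)-3-[3,4-bis(benzyloxy)phenyl]oxirane-2-carboxylate F6. Activation with pivaloyl chloride and reaction with MeNHOMe·HCl and N-methylmorpholine gives (2R,3S)-3-[3,4-bis(benzyloxy)phenyl]-N-methoxy-N-methyloxirane-2-carboxamide F7. Addition of 5 (1.2 equiv, THF, −78 °C) gives a chelated adduct that releases the ketone only on work-up, so no second equivalent of carbanion is lost. The fallback comes back at 6.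

**Step 5.** The risks are concurrent acylation of the C5 phenol and base-induced enolisation at C3 with opening of ring C. The fallback acylates both hydroxyls and then distinguishes the two esters. It sets out from 9. Exhaustive acetylation (Ac2O, pyridine, DMAP) gives (2R,3R)-2-[3,4-bis(benzyloxy)phenyl]-7-methoxy-4-oxochromane-3,5-diyl diacetate F8. The aryl acetate, the more reactive of the two, is cleaved selectively with NH4OAc in aqueous MeOH at rt. The fallback comes back at 10.

## Further compounds

F1 | step 4 | 1-(2,6-dihydroxy-4-methoxyphenyl)ethanone | COc1cc(O)c(C(C)=O)c(O)c1
F2 | step 4 | 1-[4-methoxy-2,6-bis(methoxymethoxy)phenyl]ethanone | COCOc1cc(OC)cc(OCOC)c1C(C)=O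
F3 | step 4 | (E)-3-[3,4-bis(benzyloxy)phenyl]-1-[4-methoxy-2,6-bis(methoxymethoxy)phenyl]prop-2-en-1-one | COCOc1cc(OC)cc(OCOC)c1C(=O)/C=C/c1ccc(OCc2ccccc2)c(OCc2ccccc2)c1
F4 | step 4 | [(2R,3S)-3-[3,4-bis(benzyloxy)phenyl]oxiran-2-yl][4-methoxy-2,6-bis(methoxymethoxy)phenyl]methanone | COCOc1cc(OC)cc(OCOC)c1C(=O)[C@@H]1O[C@H]1c1ccc(OCc2ccccc2)c(OCc2ccccc2)c1
F5 | step 2 | methyl rac-(2R,3S)-3-[3,4-bis(benzyloxy)phenyl]oxirane-2-carboxylate (racemic trans ester; one enantiomer drawn) | COC(=O)[C@@H]1O[C@H]1c1ccc(OCc2ccccc2)c(OCc2ccccc2)c1
F6 | step 3 | potassium (2R,3S)-3-[3,4-bis(benzyloxy)phenyl]oxirane-2-carboxylate | [K+].[O-]C(=O)[C@@H]1O[C@H]1c1ccc(OCc2ccccc2)c(OCc2ccccc2)c1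
F7 | step 3 | (2R,3S)-3-[3,4-bis(benzyloxy)phenyl]-N-methoxy-N-methyloxirane-2-carboxamide | CON(C)C(=O)[C@@H]1O[C@H]1c1ccc(OCc2ccccc2)c(OCc2ccccc2)c1
F8 | step 5 | (2R,3R)-2-[3,4-bis(benzyloxy)phenyl]-7-methoxy-4-oxochromane-3,5-diyl diacetate | COc1cc(OC(C)=O)c2c(c1)O[C@H](c1ccc(OCc3ccccc3)c(OCc3ccccc3)c1)[C@@H](OC(C)=O)C2=O
A1 | alternative 1 | 2-(hydroxymethyl)-3,5-dimethoxyphenol | COc1cc(O)c(CO)c(OC)c1
A2 | alternative 1 | (E)-2-[3,4-bis(benzyloxy)phenyl]ethenyl acetate | CC(=O)O/C=C/c1ccc(OCc2ccccc2)c(OCc2ccccc2)c1
A3 | alternative 1 | (2R,3S)-2-[3,4-bis(benzyloxy)phenyl]-5,7-dimethoxychroman-3-yl acetate | COc1cc(OC)c2c(c1)O[C@H](c1ccc(OCc3ccccc3)c(OCc3ccccc3)c1)[C@@H](OC(C)=O)C2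
A4 | alternative 2 | (2R,3R)-2-[3,4-bis(benzyloxy)phenyl]-5-bromo-4-oxo-3,4-dihydro-2H-pyran-3-yl acetate | BrC1=CO[C@H](c2ccc(OCc3ccccc3)c(OCc3ccccc3)c2)[C@@H](OC(C)=O)C1=O
A5 | alternative 2 | (1E)-1,3-dimethoxy-1-(trimethylsilyloxy)buta-1,3-diene | C=C(OC)/C=C(\OC)O[Si](C)(C)C
A6 | alternative 2 | (2R,3R)-2-[3,4-bis(benzyloxy)phenyl]-5-hydroxy-7-methoxy-4-oxochroman-3-yl acetate | COc1cc(O)c2c(c1)O[C@H](c1ccc(OCc3ccccc3)c(OCc3ccccc3)c1)[C@@H](OC(C)=O)C2=O
A7 | alternative 3 | 3,5-dimethoxy-2-(trimethylsilyl)phenyl trifluoromethanesulfonate | COc1cc(OC)c([Si](C)(C)C)c(OS(=O)(=O)C(F)(F)F)c1
A8 | alternative 3 | (2R,3S)-3-[3,4-bis(benzyloxy)phenyl]oxirane-2-carboxylic acid | OC(=O)[C@@H]1O[C@H]1c1ccc(OCc2ccccc2)c(OCc2ccccc2)c1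
A9 | alternative 3 | (2R,3R)-2-[3,4-bis(benzyloxy)phenyl]-3-hydroxy-5,7-dimethoxychroman-4-one | COc1cc(OC)c2c(c1)O[C@H](c1ccc(OCc3ccccc3)c(OCc3ccccc3)c1)[C@@H](O)C2=O
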